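**Plan**
- Retrosynthesis: remove the four benzyl ethers and take the C4 carbonyl back to the C3=C4 alkene of a 2H-chromene. Then cut C4–C4a and O1–C2 of ring C together (propargyl ether Claisen shift, then oxa-6π closure), then the O1–CMe2 ether bond, then the bond between the bridge CH2 and C8.
- Forward: the ring B phenol is made from the benzoic acid (benzylation, methyl ketone, Baeyer–Villiger). The ring A benzylic alcohol is made from 2-methylphloroglucinol (acylation, O-methylation, formylation, benzylation, reduction). Friedel–Crafts benzylation joins them, O1 is etherified, heat closes ring C, and hydration, oxidation and hydrogenolysis finish.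
- Enabling feature: in ring B, C8 carries the methylene bridge and C6 a methyl group, so C4a is the only unsubstituted carbon ortho to O1. A 2-methylbut-3-yn-2-yl group on O1 can therefore deliver C2, C3 and C4 of ring C only there.
- Stereochemistry: the target has no stereocentre; those that appear on the way (C4a in the dienone, C3 and C4 during hydration) are racemic and are erased.

Key step: step 12

Assumption: rings B and C carry chromanone numbering (O1, C2–C4, C4a, C5–C8, C8a) and ring A is the acylated ring. Compounds 1, 8, 9 and 17 are taken as purchasable. Every compound with a stereocentre is racemic; one enantiomer is written only where a relative configuration has to be shown.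

**Step 1**
Reactants: 1 3,5-dihydroxy-4-methylbenzoic acid
Product: 2 benzyl 3,5-bis(benzyloxy)-4-methylbenzoate
Conditions: BnBr (3.5 equiv), K2CO3, DMF, 60 °C
Reagents that add atoms: benzyl bromide, BrCc1ccccc1
Why: Williamson-type alkylation, in which carbonate deprotonates the acid and both phenols and all three oxygen anions are benzylated in DMF; the ester benzyl group is shed again in step 2.

**Step 2**
Reactants: 2 benzyl 3,5-bis(benzyloxy)-4-methylbenzoate
Product: 3 3,5-bis(benzyloxy)-N-methoxy-N,4-dimethylbenzamide
Conditions: MeNH(OMe)·HCl, iPrMgCl, THF, −20 → 0 °C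
Reagents that add atoms: N,O-dimethylhydroxylamine hydrochloride, CNOC.Cl
Why: Weinreb amide formation directly from an ester by aminolysis with the chloromagnesium amide of N,O-dimethylhydroxylamine, conditions under which aryl benzyl ethers are inert.

**Step 3**
Reactants: 3 3,5-bis(benzyloxy)-N-methoxy-N,4-dimethylbenzamide
Product: 5 1-[3,5-bis(benzyloxy)-4-methylphenyl]ethan-1-one, via magnesium hemiaminal chelate 4 (not isolated)
Conditions: MeMgBr, THF, 0 °C; then 1 M HCl
Reagents that add atoms: methylmagnesium bromide, C[Mg]Br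
Why: Weinreb ketone synthesis, in which chelate 4 holds the tetrahedral adduct until the acidic quench, so only one methyl group is delivered and no tertiary alcohol should form.

**Step 4**
Reactants: 5 1-[3,5-bis(benzyloxy)-4-methylphenyl]ethan-1-one
Product: 7 3,5-bis(benzyloxy)-4-methylphenol, via aryl acetate 6 (not isolated)
Conditions: mCPBA, CF3CO2H (1 equiv), CH2Cl2, rt; aq. Na2SO3/NaHCO3 wash; then K2CO3 (cat.), MeOH, rt
Reagents that add atoms: 3-chloroperoxybenzoic acid, OOC(=O)c1cccc(Cl)c1
Why: Baeyer–Villiger oxidation of an aryl methyl ketone, in which the aryl group migrates in preference to methyl and so places oxygen on the carbon that becomes C8a; mild methanolysis of acetate 6 then frees the phenol without touching the benzyl ethers.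

**Step 5**
Reactants: 8 2-methylbenzene-1,3,5-triol; 9 2-methylpropanoyl chloride
Product: 10 2-methyl-1-(2,4,6-trihydroxy-3-methylphenyl)propan-1-one
Conditions: AlCl3, PhNO2/CH2Cl2, 0 → 40 °C; aq. HCl
Reagents that add atoms: none
Why: Friedel–Crafts C-acylation of the strongly activated triol, whose two open ring carbons are equivalent and whose first acyl group deactivates the ring against a second acylation.

**Step 6**
Reactants: 10 2-methyl-1-(2,4,6-trihydroxy-3-methylphenyl)propan-1-one
Product: 11 1-(2,6-dihydroxy-4-methoxy-3-methylphenyl)-2-methylpropan-1-one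
Conditions: Me2SO4 (1.0 equiv), K2CO3 (1.1 equiv), acetone, rt
Reagents that add atoms: dimethyl sulfate, COS(=O)(=O)OC
Why: selective Williamson O-methylation, since the hydroxyl para to the carbonyl is the most acidic and is not hydrogen-bonded to the ketone, so one equivalent of alkylating agent with a weak base should methylate it ahead of the two chelated ortho hydroxyls.

**Step 7**
Reactants: 11 1-(2,6-dihydroxy-4-methoxy-3-methylphenyl)-2-methylpropan-1-one
Product: 13 2,4-dihydroxy-6-methoxy-5-methyl-3-(2-methylpropanoyl)benzaldehyde, via aryl chloromethyl methyl ether 12 (not isolated)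
Conditions: Cl2CHOMe, TiCl4, CH2Cl2, −10 → 0 °C; then aq. HCl
Reagents that add atoms: dichloromethyl methyl ether, COC(Cl)Cl; water, O
Why: Rieche formylation, in which the TiCl4-activated dichloromethyl ether attacks the single unsubstituted ring carbon (ortho to the methoxy group and one hydroxyl, para to the other) and aqueous acid hydrolyses α-chloro ether 12 to the aldehyde, an electrophile that leaves the isopropyl ketone side chain alone.

**Step 8**
Reactants: 13 2,4-dihydroxy-6-methoxy-5-methyl-3-(2-methylpropanoyl)benzaldehyde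
Product: 14 2,4-bis(benzyloxy)-6-methoxy-5-methyl-3-(2-methylpropanoyl)benzaldehyde
Conditions: BnBr (2.5 equiv), K2CO3, DMF, 70 °C
Reagents that add atoms: benzyl bromide, BrCc1ccccc1
Why: Williamson benzylation of both chelated phenols, for which potassium phenoxides in a dipolar aprotic solvent react at oxygen and warming overcomes the hydrogen bonding to the two carbonyl groups.

**Step 9**
Reactants: 14 2,4-bis(benzyloxy)-6-methoxy-5-methyl-3-(2-methylpropanoyl)benzaldehyde
Product: 15 1-[2,6-bis(benzyloxy)-3-(hydroxymethyl)-4-methoxy-5-methylphenyl]-2-methylpropan-1-one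
Conditions: NaBH4, THF/MeOH, −20 → 0 °C
Reagents that add atoms: none
Why: chemoselective borohydride reduction, in which the aldehyde is reduced in the cold while the isopropyl ketone, twisted out of conjugation between two benzyloxy groups, is too hindered to react.

**Step 10**
Reactants: 15 1-[2,6-bis(benzyloxy)-3-(hydroxymethyl)-4-methoxy-5-methylphenyl]-2-methylpropan-1-one; 7 3,5-bis(benzyloxy)-4-methylphenol (3 equiv)
Product: 16 1-[2,6-bis(benzyloxy)-3-{[2,4-bis(benzyloxy)-6-hydroxy-3-methylphenyl]methyl}-4-methoxy-5-methylphenyl]-2-methylpropan-1-one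
Conditions: BF3·OEt2 (0.2 equiv), CH2Cl2, −40 → 0 °C
Reagents that add atoms: none
Why: dehydrative Friedel–Crafts benzylation, in which ionisation of 15 with loss of its hydroxyl as water gives a benzylic cation stabilised by two ortho and one para alkoxy group and phenol 7 captures it at one of its two equivalent carbons ortho to the hydroxyl; the excess of 7 limits double alkylation and catalytic Lewis acid in the cold spares the benzyl ethers.

**Step 11**
Reactants: 16 the diarylmethane phenol of step 10; 17 3-chloro-3-methylbut-1-yne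
Product: 18 1-[2,6-bis(benzyloxy)-3-({2,4-bis(benzyloxy)-3-methyl-6-[(2-methylbut-3-yn-2-yl)oxy]phenyl}methyl)-4-methoxy-5-methylphenyl]-2-methylpropan-1-one
Conditions: DBU, CuCl2·2H2O (cat.), MeCN, 0 °C → rt
Reagents that add atoms: none
Why: copper-catalysed propargylic etherification, in which the copper-activated tertiary propargylic chloride is substituted by the phenoxide at the tertiary carbon, the standard route to aryl 1,1-dimethylpropargyl ethers that also tolerates an ortho substituent; 16 has only this one free hydroxyl.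

**Step 12**
Reactants: 18 the aryl 2-methylbut-3-yn-2-yl ether of step 11
Product: 22 1-[2,6-bis(benzyloxy)-3-{[5,7-bis(benzyloxy)-2,2,6-trimethyl-2H-chromen-8-yl]methyl}-4-methoxy-5-methylphenyl]-2-methylpropan-1-one, via allenyl cyclohexadienone 19 (not isolated), via ortho-allenyl phenol 20 (not isolated), via ortho-quinone methide 21 (not isolated)
Conditions: PhNEt2, 170 °C, argon
Reagents that add atoms: none
Why: A [3,3]-sigmatropic (propargyl Claisen) shift joins the alkyne terminus to C4a and breaks the O1–CMe2 bond to give dienone 19, which enolises to phenol 20, and a 1,5-hydrogen shift from the phenol oxygen to the central allene carbon then gives ortho-quinone methide 21. Ring C closes by thermal oxa-6π electrocyclisation of this 1-oxatriene, forming O1–C2 at the gem-dimethyl terminus as a six-membered ring. The closest known reaction is the thermal conversion of aryl 1,1-dimethylpropargyl ethers into 2,2-dimethyl-2H-chromenes. No stereocentre remains, since C4a of 19 is lost on enolisation and the product is planar at C3 and C4. The step needs regioselection between the two carbons ortho to O1: a shift to C8, which carries the methylene bridge, gives a dienone that cannot enolise and can only revert, and the para carbon C6 is methylated, so all material should drain through C4a. The benzyl ethers and the hindered ketone are spectators in the hot, weakly basic solvent.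

**Step 13**
Reactants: 22 the tetra-O-benzyl 2H-chromene of step 12
Product: 24 1-[2,6-bis(benzyloxy)-3-{[5,7-bis(benzyloxy)-4-hydroxy-2,2,6-trimethyl-3,4-dihydro-2H-chromen-8-yl]methyl}-4-methoxy-5-methylphenyl]-2-methylpropan-1-one (racemic), via trans organomercurial acetate 23 (not isolated)
Conditions: Hg(OAc)2, THF/H2O, rt; then NaBH4, aq. NaOH, 0 °C
Reagents that add atoms: water, O; mercury diacetate, CC(=O)O[Hg]OC(C)=O (retained in 23 only)
Why: Markovnikov oxymercuration–demercuration, in which water opens the mercurinium ion at benzylic C4 (positive charge there is stabilised by O1, O5 and O7 through ring B) to give trans adduct 23 and borohydride replaces mercury by hydrogen at C3; the new C4 stereocentre is racemic and disappears in step 14, and every arene carbon of rings A and B is substituted, so no aryl mercuration can compete.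

**Step 14**
Reactants: 24 the chroman-4-ol of step 13
Product: 25 5,7-bis(benzyloxy)-8-{[2,4-bis(benzyloxy)-6-methoxy-5-methyl-3-(2-methylpropanoyl)phenyl]methyl}-2,2,6-trimethyl-2,3-dihydro-4H-chromen-4-one
Conditions: Dess–Martin periodinane, CH2Cl2, rt
Reagents that add atoms: none
Why: Dess–Martin oxidation of the secondary benzylic alcohol to the chroman-4-one under near-neutral conditions that leave the benzyl ethers and the diarylmethane untouched.

**Step 15**
Reactants: 25 the tetra-O-benzyl chromanone of step 14
Product: 26 mallopallidol, 5,7-dihydroxy-8-{[2,4-dihydroxy-6-methoxy-5-methyl-3-(2-methylpropanoyl)phenyl]methyl}-2,2,6-trimethyl-2,3-dihydro-4H-chromen-4-one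
Conditions: H2 (1 atm), 10% Pd/C, EtOAc/MeOH, rt
Reagents that add atoms: none
Why: catalytic hydrogenolysis of the four aryl benzyl ethers under neutral conditions, which should spare the methyl ether, the two electron-rich aryl ketones (vinylogous esters, hydrogen-bonded once the ortho hydroxyls are freed) and the acid- and base-sensitive methylene bridge.

**Compound list**
1 | 3,5-dihydroxy-4-methylbenzoic acid | Cc1c(O)cc(C(=O)O)cc1O | starting material
2 | benzyl 3,5-bis(benzyloxy)-4-methylbenzoate | Cc1c(OCc2ccccc2)cc(C(=O)OCc2ccccc2)cc1OCc1ccccc1 | intermediate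
3 | 3,5-bis(benzyloxy)-N-methoxy-N,4-dimethylbenzamide | CON(C)C(=O)c1cc(OCc2ccccc2)c(C)c(OCc2ccccc2)c1 | intermediate
4 | magnesium hemiaminal chelate, bromomagnesium 1-[3,5-bis(benzyloxy)-4-methylphenyl]-1-[methoxy(methyl)amino]ethoxide (racemic, formed in the flask) | CON(C)C(C)(O[Mg]Br)c1cc(OCc2ccccc2)c(C)c(OCc2ccccc2)c1 | intermediate
5 | 1-[3,5-bis(benzyloxy)-4-methylphenyl]ethan-1-one | CC(=O)c1cc(OCc2ccccc2)c(C)c(OCc2ccccc2)c1 | intermediate
6 | 3,5-bis(benzyloxy)-4-methylphenyl acetate (formed in the flask) | CC(=O)Oc1cc(OCc2ccccc2)c(C)c(OCc2ccccc2)c1 | intermediate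
7 | 3,5-bis(benzyloxy)-4-methylphenol | Cc1c(OCc2ccccc2)cc(O)cc1OCc1ccccc1 | intermediate
8 | 2-methylbenzene-1,3,5-triol | Cc1c(O)cc(O)cc1O | starting material
9 | 2-methylpropanoyl chloride | CC(C)C(=O)Cl | starting material
10 | 2-methyl-1-(2,4,6-trihydroxy-3-methylphenyl)propan-1-one | CC(C)C(=O)c1c(O)cc(O)c(C)c1O | intermediate
11 | 1-(2,6-dihydroxy-4-methoxy-3-methylphenyl)-2-methylpropan-1-one | COc1cc(O)c(C(=O)C(C)C)c(O)c1C | intermediate
12 | 1-{3-[chloro(methoxy)methyl]-2,6-dihydroxy-4-methoxy-5-methylphenyl}-2-methylpropan-1-one (racemic, formed in the flask) | COc1c(C)c(O)c(C(=O)C(C)C)c(O)c1C(Cl)OC | intermediate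
13 | 2,4-dihydroxy-6-methoxy-5-methyl-3-(2-methylpropanoyl)benzaldehyde | COc1c(C)c(O)c(C(=O)C(C)C)c(O)c1C=O | intermediate
14 | 2,4-bis(benzyloxy)-6-methoxy-5-methyl-3-(2-methylpropanoyl)benzaldehyde | COc1c(C)c(OCc2ccccc2)c(C(=O)C(C)C)c(OCc2ccccc2)c1C=O | intermediate
15 | 1-[2,6-bis(benzyloxy)-3-(hydroxymethyl)-4-methoxy-5-methylphenyl]-2-methylpropan-1-one | COc1c(C)c(OCc2ccccc2)c(C(=O)C(C)C)c(OCc2ccccc2)c1CO | intermediate
16 | 1-[2,6-bis(benzyloxy)-3-{[2,4-bis(benzyloxy)-6-hydroxy-3-methylphenyl]methyl}-4-methoxy-5-methylphenyl]-2-methylpropan-1-one | COc1c(C)c(OCc2ccccc2)c(C(=O)C(C)C)c(OCc2ccccc2)c1Cc1c(OCc2ccccc2)c(C)c(OCc2ccccc2)cc1O | intermediate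
17 | 3-chloro-3-methylbut-1-yne | CC(C)(Cl)C#C | starting material
18 | 1-[2,6-bis(benzyloxy)-3-({2,4-bis(benzyloxy)-3-methyl-6-[(2-methylbut-3-yn-2-yl)oxy]phenyl}methyl)-4-methoxy-5-methylphenyl]-2-methylpropan-1-one | COc1c(C)c(OCc2ccccc2)c(C(=O)C(C)C)c(OCc2ccccc2)c1Cc1c(OCc2ccccc2)c(C)c(OCc2ccccc2)cc1OC(C)(C)C#C | intermediate
19 | allenyl cyclohexadienone: 3,5-bis(benzyloxy)-2-{[2,4-bis(benzyloxy)-6-methoxy-5-methyl-3-(2-methylpropanoyl)phenyl]methyl}-4-methyl-6-(3-methylbuta-1,2-dien-1-yl)cyclohexa-2,4-dien-1-one (racemic, formed in the flask) | COc1c(C)c(OCc2ccccc2)c(C(=O)C(C)C)c(OCc2ccccc2)c1CC1=C(OCc2ccccc2)C(C)=C(OCc2ccccc2)C(C=C=C(C)C)C1=O | intermediate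
20 | ortho-allenyl phenol: 1-[2,6-bis(benzyloxy)-3-{[2,4-bis(benzyloxy)-6-hydroxy-3-methyl-5-(3-methylbuta-1,2-dien-1-yl)phenyl]methyl}-4-methoxy-5-methylphenyl]-2-methylpropan-1-one (formed in the flask) | COc1c(C)c(OCc2ccccc2)c(C(=O)C(C)C)c(OCc2ccccc2)c1Cc1c(OCc2ccccc2)c(C)c(OCc2ccccc2)c(C=C=C(C)C)c1O | intermediate
21 | ortho-quinone methide: 3,5-bis(benzyloxy)-2-{[2,4-bis(benzyloxy)-6-methoxy-5-methyl-3-(2-methylpropanoyl)phenyl]methyl}-4-methyl-6-(3-methylbut-2-en-1-ylidene)cyclohexa-2,4-dien-1-one, dimethylvinyl group syn to the ring carbonyl (formed in the flask) | CC(C)=C/C=C1\C(=O)C(Cc2c(OC)c(C)c(OCc3ccccc3)c(C(=O)C(C)C)c2OCc2ccccc2)=C(OCc2ccccc2)C(C)=C1OCc1ccccc1 | intermediate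
22 | 1-[2,6-bis(benzyloxy)-3-{[5,7-bis(benzyloxy)-2,2,6-trimethyl-2H-chromen-8-yl]methyl}-4-methoxy-5-methylphenyl]-2-methylpropan-1-one | COc1c(C)c(OCc2ccccc2)c(C(=O)C(C)C)c(OCc2ccccc2)c1Cc1c(OCc2ccccc2)c(C)c(OCc2ccccc2)c2c1OC(C)(C)C=C2 | intermediate
23 | trans-3-(acetoxymercurio)-4-hydroxy adduct of 22 (racemic, one enantiomer written, formed in the flask) | COc1c(C)c(OCc2ccccc2)c(C(=O)C(C)C)c(OCc2ccccc2)c1Cc1c(OCc2ccccc2)c(C)c(OCc2ccccc2)c2c1OC(C)(C)[C@@H]([Hg]OC(C)=O)[C@@H]2O | intermediate
24 | 1-[2,6-bis(benzyloxy)-3-{[5,7-bis(benzyloxy)-4-hydroxy-2,2,6-trimethyl-3,4-dihydro-2H-chromen-8-yl]methyl}-4-methoxy-5-methylphenyl]-2-methylpropan-1-one (racemic) | COc1c(C)c(OCc2ccccc2)c(C(=O)C(C)C)c(OCc2ccccc2)c1Cc1c(OCc2ccccc2)c(C)c(OCc2ccccc2)c2c1OC(C)(C)CC2O | intermediate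
25 | 5,7-bis(benzyloxy)-8-{[2,4-bis(benzyloxy)-6-methoxy-5-methyl-3-(2-methylpropanoyl)phenyl]methyl}-2,2,6-trimethyl-2,3-dihydro-4H-chromen-4-one | COc1c(C)c(OCc2ccccc2)c(C(=O)C(C)C)c(OCc2ccccc2)c1Cc1c(OCc2ccccc2)c(C)c(OCc2ccccc2)c2c1OC(C)(C)CC2=O | intermediate
26 | mallopallidol | COc1c(C)c(O)c(C(=O)C(C)C)c(O)c1Cc1c(O)c(C)c(O)c2c1OC(C)(C)CC2=O | target

**Totals**
Total step count: 15.
Longest linear sequence: 11 steps (8 → 26 through steps 5–15); the ring B branch (steps 1–4, then 10–15) has 10.

**Steps most likely to fail**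

Step 10. The product phenol keeps one activated ortho carbon, so a second benzylation can follow the first, and the Lewis acid can promote loss or migration of a benzyl group next to the ketone. The fallback sets out from phenol 7 and aldehyde 14 and forms the same C–C bond under basic chelation control. Phenol 7 is converted into its bromomagnesium phenoxide with EtMgBr in toluene and added to 14 through a six-membered chelated transition state (ortho-specific hydroxyalkylation of a magnesium phenoxide), which should give the diaryl carbinol F1. Ionic hydrogenation of the doubly benzylic hydroxyl with Et3SiH and CF3CO2H in CH2Cl2 at −40 °C then returns to the route at 16, with alcohol 15 bypassed.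

Step 13. Mercuration may be slow or incomplete beside the peri benzyloxy group, and the ring A ketone may be partly reduced during demercuration. The fallback sets out from chromene 22 and uses radical hydration in place of the ionic addition. With Co(acac)2 (cat.), PhSiH3 and O2 in THF at rt (Mukaiyama hydration), hydrogen-atom transfer to C3 should give the benzylic C4 radical, which traps oxygen. The C4 hydroperoxide F2 that forms beside the alcohol is reduced in the same flask with PPh3, and the sequence returns at 24.

Step 6. Methylation may spread to a chelated ortho hydroxyl or stop short, leaving mixtures of ethers that are hard to separate. The fallback sets out from 10 and replaces selective alkylation by selective dealkylation. Exhaustive methylation (Me2SO4 in excess, K2CO3, acetone, reflux) should give the trimethyl ether F3. AlCl3 in chlorobenzene at 80 °C then cleaves the two methoxy groups flanking the ketone by chelation and spares the para methoxy group, returning to the route at 11.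

**Further compounds**
F1 | step 10 | 1-[2,6-bis(benzyloxy)-3-{[2,4-bis(benzyloxy)-6-hydroxy-3-methylphenyl](hydroxy)methyl}-4-methoxy-5-methylphenyl]-2-methylpropan-1-one (racemic) | COc1c(C)c(OCc2ccccc2)c(C(=O)C(C)C)c(OCc2ccccc2)c1C(O)c1c(OCc2ccccc2)c(C)c(OCc2ccccc2)cc1O
F2 | step 13 | 1-[2,6-bis(benzyloxy)-3-{[5,7-bis(benzyloxy)-4-hydroperoxy-2,2,6-trimethyl-3,4-dihydro-2H-chromen-8-yl]methyl}-4-methoxy-5-methylphenyl]-2-methylpropan-1-one (racemic) | COc1c(C)c(OCc2ccccc2)c(C(=O)C(C)C)c(OCc2ccccc2)c1Cc1c(OCc2ccccc2)c(C)c(OCc2ccccc2)c2c1OC(C)(C)CC2OO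
F3 | step 6 | 2-methyl-1-(2,4,6-trimethoxy-3-methylphenyl)propan-1-one | COc1cc(OC)c(C(=O)C(C)C)c(OC)c1C
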